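The target forms when intermediate meets coupling partner on the second catalyst, but the partner also condenses with itself, so charging more of it may either speed the target or feed the self-condensation product.

all flasks: starting material 10 mM; free catalyst 20 µM; second catalyst 10 µM; time 8.0 s
- violet: coupling partner 15.0 mM
- green: coupling partner 50.0 mM
- teal: coupling partner 150 mM

    2 coupling partner → self-condensation product (k1 = 2.4 /M/s)
    coupling partner + second catalyst + intermediate → second catalyst + target (k2 = 7.7 × 10⁵ /M²/s)
    starting material + free catalyst → free catalyst + intermediate (k3 = 21000 /M/s)

- where a step has two of a species, its rate is k times that concentration squared, and two are used at each turn
- "hardly changes" means that all values lie within two and a half points (for a concentration: within two and a half percent of the largest)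
- run time (violet): 8.0 s

- amount of intermediate at the end, in percent of the starting material charged for violet, green, teal, in this order
- the course of these numbers from the first flask to the last (rises all the way / hardly changes / rises, then falls / falls, then rises / falls all the way)

We turn the question round: for the intermediate left at the end to rise from violet to teal, a larger charge of partner would have to leave less partner, summed over the run, than a smaller charge does. At the violet charge the starting material has a half-life of 1.7 s by its own step and the intermediate one of 6.0 s by coupling, so at the start the first half-life is shorter than the second. That comparison drifts, since the starting material runs down while the intermediate's pseudo-first-order use follows the falling partner.

We therefore carry one quantity, the coupling count: the number of intermediate lifetimes the run offers, which is the coupling constant times the second catalyst times the partner's sum over time. With self-condensation as the partner's loss, that sum is the logarithm of the factor by which the partner has been thinned at the end, divided by the doubled self-condensation constant. This gives 0.730 for violet, 1.72 for green and 3.07 for teal. The partner's first half-life by self-condensation shrinks from 13.9 s in violet to 1.39 s in teal, yet ten times the charge still multiplies the count by 4.21, so the teal count stands higher than the violet one, the opposite of what the reversal asks.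

Letting the intermediate start its exposure at the starting material's half-life, we commit to 55.7 %, 29.5 % and 15.8 %. We expect these to stand low, because full coupling would take 66.7 % of the violet partner, which our count leaves in the flask.

The forecast, higher than our figures, gave 63 %, 38 % and 23 %, a course that falls all the way, holding that “More partner always consumes more intermediate”.

The simulation gives 62.7 %, 37.7 % and 23.7 %, a course that falls all the way, each number above ours . In violet the making step had half its turnover behind it at 1.57 s, when intermediate was made 4.90 times faster than used, and by 8.00 s making ran at 0.425 of use, with 48 % of the partner left. Our count of 3.07 for teal takes self-condensation as the partner's loss, and at 8.00 s the teal self-condensation product held more partner than the teal target did, 123 mM against 7.28 mM, while behind our violet count of 0.730 the same two stood at 4.50 mM and 3.38 mM.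

All constants were drawn at random within sensible limits; the result is computed.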